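The route rests on cutting the bond between the ketone carbon on C8 of the coumarin's benzo ring and the ester-bearing methine. That methine is allylic to the isopropenyl CH2=C(CH3) unit. Carbonyl carbon, methine and 1,1-disubstituted alkene are therefore the retron of a carbonyl allylation with allylic transposition. A Cr(salen)-catalysed enantioselective Nozaki–Hiyama–Kishi acyloxyallylation joins 8-formyl-5,7-dimethoxycoumarin to 3-chloro-2-methylpropenyl senecioate, itself made by adding senecioyl chloride to methacrolein. One operation forms the C–C bond, unmasks the isopropenyl group, sets the methine configuration and delivers the senecioate already in place. A non-basic oxidation of the benzylic carbinol finishes the synthesis.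

Key step: step 3

Assumption: the (R,R)-salen ligand is taken to direct the allyl group to the Re face of the formyl group of 3. Both ligand antipodes are commercial, so the other one is used if the sense of induction proves reversed.

Step 1
Reactants: 1 5,7-dimethoxycoumarin (limettin)
Product: 3 5,7-dimethoxy-2-oxo-2H-chromene-8-carbaldehyde, via aryl iminium salt 2 (not isolated)
Conditions: POCl3 (3 equiv), DMF, ClCH2CH2Cl, 0 → 75 °C; then ice/H2O
Reagents that add atoms: N,N-dimethylformamide, CN(C)C=O (formyl carbon); water, O (formyl oxygen); phosphoryl chloride, O=P(Cl)(Cl)Cl (counter-ion of 2 only)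
Why: Vilsmeier–Haack formylation, in which the chloroiminium ion should attack C8 (ortho to 7-OMe, para to 5-OMe, flanked by the substituent-free ring oxygen) rather than C6, which is screened by the 5-OMe methyl group that peri H-4 turns towards it; hydrolysis of 2 then gives 3, and no stereocentre is formed.

Step 2
Reactants: 4 methacrolein; 5 3-methylbut-2-enoyl chloride (senecioyl chloride)
Product: 7 3-chloro-2-methylprop-1-en-1-yl 3-methylbut-2-enoate (E/Z mixture), via 1-chloro-2-methylallyl senecioate 6 (not isolated)
Conditions: ZnCl2 (3 mol %), CH2Cl2, −10 °C → rt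
Reagents that add atoms: none
Why: Lewis-acid-catalysed addition of an acyl chloride to an enal gives 6 by 1,2-chloroacylation, and its allylic chloride shifts (1,3) under ZnCl2 to the more stable enol ester 7; neither the E/Z ratio nor residual 6 matters, because all converge on one allylchromium species in step 3.

Step 3
Reactants: 3 5,7-dimethoxy-2-oxo-2H-chromene-8-carbaldehyde; 7 3-chloro-2-methylprop-1-en-1-yl 3-methylbut-2-enoate
Product: 10 (1S,2S)-1-(5,7-dimethoxy-2-oxo-2H-chromen-8-yl)-1-hydroxy-3-methylbut-3-en-2-yl 3-methylbut-2-enoate, via allylchromium(III) salen complex 8 (not isolated), via trimethylsilyl ether 9 (not isolated)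
Conditions: CrCl3 (10 mol %), Mn (3 equiv), (R,R)-N,N′-bis(3,5-di-tert-butylsalicylidene)-1,2-cyclohexanediamine (12 mol %), Et3N (25 mol %), MeCN, rt; then 7 (1.5 equiv), 3, TMSCl (1.5 equiv), MeCN/CH2Cl2, rt; then 10 % aq citric acid, THF, 0 °C
Reagents that add atoms: chlorotrimethylsilane, C[Si](C)(C)Cl (silyl group of 9 only); chromium(III) chloride, Cl[Cr](Cl)Cl, and the (R,R)-salen ligand, CC(C)(C)c1cc(C=N[C@@H]2CCCC[C@H]2N=Cc2cc(cc(c2O)C(C)(C)C)C(C)(C)C)c(O)c(c1)C(C)(C)C (metal fragment of 8 only)
Why: Mn(0) reduces the Cr(III)(salen) precatalyst to Cr(II), two Cr(II) centres convert the allylic chloride 7 (and any residual 6) by successive single-electron transfers into σ-allylchromium(III) complex 8 with the metal on the unoxygenated CH2 terminus, and 8 adds through its γ-carbon, the enol-ester CH, to the formyl carbon of 3 (SE2′), so the C=C bond moves into the isopropenyl position as the new C–C bond forms. The closest known reaction type is the catalytic enantioselective Nozaki–Hiyama–Kishi α-hydroxyallylation of aldehydes with 3-chloropropenyl esters under Cr(salen)/Mn/TMSCl, and no ring is closed. The carbinol centre is set by the C2-symmetric salen ligand, which should expose the Re face of the aldehyde, and the ester-bearing centre follows from the syn topicity typical of salen-bound γ-substituted allylchromium reagents, whose E and Z forms interconvert faster than they add, so (1S,2S)-10 should result. Because the carbinol centre is erased in step 4, the anti isomer, which carries the opposite configuration at the ester-bearing carbon, has to be removed by chromatography at this stage, where crystallisation can also raise the enantiomeric purity. Chemoselectivity for the aldehyde over the coumarin lactone, its C3=C4 enoate and the senecioate is secured by the low basicity and marked aldehyde preference of organochromium(III) reagents. TMSCl silylates the chromium alkoxide at once to give 9, which turns the catalyst over and keeps the senecioyl group from migrating to the neighbouring oxygen, and mild aqueous acid then frees the alcohol.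

Step 4
Reactants: 10 (1S,2S)-1-(5,7-dimethoxy-2-oxo-2H-chromen-8-yl)-1-hydroxy-3-methylbut-3-en-2-yl 3-methylbut-2-enoate
Product: 11 (S)-1-(5,7-dimethoxy-2-oxo-2H-chromen-8-yl)-3-methyl-1-oxobut-3-en-2-yl 3-methylbut-2-enoate (target)
Conditions: Dess–Martin periodinane (1.3 equiv), CH2Cl2, 0 °C → rt
Reagents that add atoms: none
Why: Dess–Martin oxidation proceeds by alkoxide exchange at iodine(V) and internal removal of the carbinol hydrogen under non-basic conditions, so the acidic C–H of the ester-bearing (S)-centre should not enolise, the isopropenyl alkene should stay out of conjugation, and only the carbinol stereocentre is erased.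

Compound list
1 | 5,7-dimethoxycoumarin (limettin) | COc1cc(OC)c2ccc(=O)oc2c1 | starting material
2 | [(5,7-dimethoxy-2-oxo-2H-chromen-8-yl)methylidene]dimethyliminium dichlorophosphate | C[N+](C)=Cc1c(OC)cc(OC)c2ccc(=O)oc12.[O-]P(=O)(Cl)Cl | intermediate
3 | 5,7-dimethoxy-2-oxo-2H-chromene-8-carbaldehyde | O=Cc1c(OC)cc(OC)c2ccc(=O)oc12 | intermediate
4 | methacrolein | C=C(C)C=O | starting material
5 | 3-methylbut-2-enoyl chloride (senecioyl chloride) | CC(C)=CC(=O)Cl | starting material
6 | 1-chloro-2-methylallyl 3-methylbut-2-enoate (racemic) | C=C(C)C(Cl)OC(=O)C=C(C)C | intermediate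
7 | 3-chloro-2-methylprop-1-en-1-yl 3-methylbut-2-enoate (E/Z mixture) | CC(C)=CC(=O)OC=C(C)CCl | intermediate
8 | [2-methyl-3-(3-methylbut-2-enoyloxy)allyl]chromium(III) (R,R)-salen complex (N→Cr bonds not drawn) | CC(C)=CC(=O)OC=C(C)C[Cr]1Oc2c(C=N[C@@H]3CCCC[C@H]3N=Cc3cc(cc(c3O1)C(C)(C)C)C(C)(C)C)cc(cc2C(C)(C)C)C(C)(C)C | intermediate
9 | (1S,2S)-1-(5,7-dimethoxy-2-oxo-2H-chromen-8-yl)-3-methyl-1-(trimethylsilyloxy)but-3-en-2-yl 3-methylbut-2-enoate | C=C(C)[C@H](OC(=O)C=C(C)C)[C@@H](O[Si](C)(C)C)c1c(OC)cc(OC)c2ccc(=O)oc12 | intermediate
10 | (1S,2S)-1-(5,7-dimethoxy-2-oxo-2H-chromen-8-yl)-1-hydroxy-3-methylbut-3-en-2-yl 3-methylbut-2-enoate (syn) | C=C(C)[C@H](OC(=O)C=C(C)C)[C@@H](O)c1c(OC)cc(OC)c2ccc(=O)oc12 | intermediate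
11 | (S)-1-(5,7-dimethoxy-2-oxo-2H-chromen-8-yl)-3-methyl-1-oxobut-3-en-2-yl 3-methylbut-2-enoate | C=C(C)[C@H](OC(=O)C=C(C)C)C(=O)c1c(OC)cc(OC)c2ccc(=O)oc12 | target

Total step count: 4. Longest linear sequence: 3 (1 → 3 → 10 → 11).

Steps most likely to fail

Step 3. Several things may go wrong here:
- Facial selectivity or syn/anti selectivity may be poor with the di-ortho-substituted aldehyde and the β-methylated allyl donor.
- Reductive pinacol coupling of the aldehyde may compete.
- The acyl group may migrate before the alkoxide is silylated.

The fallback replaces catalyst control by reagent control. It sets out from 3 and comes back to the route at 11.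
- Methallyl alcohol is converted with MOMCl/iPr2NEt into 3-(methoxymethoxy)-2-methylprop-1-ene F1.
- This ether is lithiated (s-BuLi, THF, −78 °C), trapped with (+)-B-methoxydiisopinocampheylborane (from (−)-α-pinene) and treated with BF3·OEt2. This should give (Z)-[3-(methoxymethoxy)-2-methylallyl]diisopinocampheylborane F2.
- The borane adds to the Re face of 3 at −78 °C through a chair Zimmerman–Traxler transition state (NaBO3 work-up). The product should be 8-[(1S,2S)-1-hydroxy-2-(methoxymethoxy)-3-methylbut-3-en-1-yl]-5,7-dimethoxycoumarin F3.
- Dess–Martin oxidation gives 8-[(S)-2-(methoxymethoxy)-3-methylbut-3-enoyl]-5,7-dimethoxycoumarin F4.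
- TMSBr at −30 °C frees 8-[(S)-2-hydroxy-3-methylbut-3-enoyl]-5,7-dimethoxycoumarin F5.
- Acylation with 5 (pyridine, CH2Cl2, −20 °C) gives 11.

Step 4. The senecioyl group may migrate in the free alcohol before oxidation. The new α-acyloxy ketone may also enolise, which would erode configuration or draw the alkene into conjugation.

The fallback never exposes the free alcohol. It sets out from 9 and comes back at 11.
- Step 3 is worked up with pH 7 buffer, so silyl ether 9 is isolated.
- The electron-rich benzylic silyl ether is oxidised directly by hydride abstraction with DDQ (CH2Cl2/pH 7 buffer, rt).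
- This fallback makes no new compound (F0).

Step 1. Attack at C6 may compete with attack at C8, or conversion may be low because the lactone-bearing ring is only moderately nucleophilic.

The fallback fixes the position with a halogen before the carbon is introduced. It sets out from 1 and comes back at 3.
- Iodination (NIS, cat. TFA, MeCN) should give 8-iodo-5,7-dimethoxycoumarin F6.
- F6 can be purified by crystallisation and its site of substitution checked.
- It is then converted into 3 by palladium-catalysed reductive carbonylation (Pd(PPh3)4, CO, slow addition of Bu3SnH, THF, 50 °C).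

Further compounds
F1 | step 3 | 3-(methoxymethoxy)-2-methylprop-1-ene | C=C(C)COCOC
F2 | step 3 | (Z)-[3-(methoxymethoxy)-2-methylallyl]diisopinocampheylborane (Ipc groups from (−)-α-pinene) | COCO/C=C(/C)CB([C@H]1C[C@H]2C[C@@H]([C@@H]1C)C2(C)C)[C@H]1C[C@H]2C[C@@H]([C@@H]1C)C2(C)C
F3 | step 3 | 8-[(1S,2S)-1-hydroxy-2-(methoxymethoxy)-3-methylbut-3-en-1-yl]-5,7-dimethoxycoumarin | C=C(C)[C@H](OCOC)[C@@H](O)c1c(OC)cc(OC)c2ccc(=O)oc12
F4 | step 3 | 8-[(S)-2-(methoxymethoxy)-3-methylbut-3-enoyl]-5,7-dimethoxycoumarin | C=C(C)[C@H](OCOC)C(=O)c1c(OC)cc(OC)c2ccc(=O)oc12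
F5 | step 3 | 8-[(S)-2-hydroxy-3-methylbut-3-enoyl]-5,7-dimethoxycoumarin | C=C(C)[C@H](O)C(=O)c1c(OC)cc(OC)c2ccc(=O)oc12
F0 | step 4 | none | none
F6 | step 1 | 8-iodo-5,7-dimethoxycoumarin | COc1cc(OC)c2ccc(=O)oc2c1I
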